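## Retrosynthetic overview

1. Target 28 comes from triene diester 27 by a late peracid epoxidation of the C1=C10 olefin; 27 comes from 8β-alcohol 22 and epoxy acid 25 (made from tiglyl alcohol).
2. Key step: 22 comes from aldehyde 21 by a SmI2 ketyl-radical 10-exo macrocyclisation that forms C7–C8 on a preformed butenolide. Loss of methoxide from the samarium enolate unveils the α-methylene lactone; C7 and C8 are set here.
3. 21 comes from butenolide 17 (C3 acylation, desilylation, oxidation); 17 from Z-iodoallylic alcohol 16 by Pd carbonylative lactonisation; 16 from enynediol 14 by directed trans-hydroalumination/iodination.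
4. 14 comes from vinyl iodide 7 and aldehyde 13 by a Nozaki–Hiyama–Kishi union (C3–C4). 7 is built from but-2-yn-1-ol and methyl propargyl ether; 13 from a silyl butynyl ether, Me3Al and oxirane.
5. Ring order: butenolide (step 8), ten-membered carbocycle (step 12), ring oxirane (step 16); the side-chain oxirane arrives preformed.

Atom labels C1–C15 are those of the germacranolide skeleton of the target (C1/C10 oxirane, C3 and C8 ester carbons, C6 lactone carbinol, C12 lactone carbonyl, C13 exocyclic methylene).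

Assumption: the sense of induction in steps 3 and 6 is taken from the published models for these ligands and was not verified here; both ligands are available as either antipode, and the other antipode is used if the opposite carbinol forms.

## Route

Step 1
Reactants: 1 but-2-yn-1-ol
Product: 3 (Z)-3-iodobut-2-en-1-ol, via cyclic alkenylaluminate 2 (not isolated)
Conditions: NaAlH2(OCH2CH2OMe)2, THF, 0 °C → rt; then I2, THF, −78 → 0 °C
Reagents that add atoms: iodine, II
Why: Hydroxyl-directed trans-hydroalumination of the propargylic alcohol places aluminium on the distal alkyne carbon, and iodination with retention gives the Z iodide.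

Step 2
Reactants: 3 (Z)-3-iodobut-2-en-1-ol
Product: 4 (Z)-3-iodobut-2-enal
Conditions: MnO2, CH2Cl2, rt, dark; used crude
Reagents that add atoms: none
Why: Heterogeneous allylic oxidation with MnO2 is neutral and mild, so the Z geometry of the iodoenal is kept.

Step 3
Reactants: 4 (Z)-3-iodobut-2-enal; 5 3-methoxyprop-1-yne
Product: 7 (4R,5Z)-6-iodo-1-methoxyhept-5-en-2-yn-4-ol, via alkynylzinc 6 (not isolated)
Conditions: 5, Me2Zn, toluene, rt; then (S,S)-ProPhenol (20 mol %), Ph3P=O (40 mol %), 4, 0 °C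
Reagents that add atoms: none
Why: Trost dinuclear-zinc asymmetric alkynylation of an enal, in which the chiral ligand pocket exposes the Si face of the aldehyde to the zinc alkynylide and sets the 4R carbinol (C6).

Step 4
Reactants: 8 tert-butyl(but-3-yn-1-yloxy)dimethylsilane; 9 oxirane
Product: 12 (3E)-6-[(tert-butyldimethylsilyl)oxy]-4-methylhex-3-en-1-ol, via alkenyldimethylalane 10 (not isolated), via lithium alkenylalanate 11 (not isolated)
Conditions: Me3Al, Cp2ZrCl2 (20 mol %), CH2Cl2, 0 °C → rt; then n-BuLi, THF–hexane, −78 → 0 °C; then oxirane, 0 °C → rt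
Reagents that add atoms: trimethylaluminium, C[Al](C)C
Why: Negishi zirconium-catalysed syn-carboalumination fixes the E trisubstituted olefin (C1=C10 with C14), and the alanate opens oxirane with retention at the alkenyl carbon.

Step 5
Reactants: 12 (3E)-6-[(tert-butyldimethylsilyl)oxy]-4-methylhex-3-en-1-ol
Product: 13 (3E)-6-[(tert-butyldimethylsilyl)oxy]-4-methylhex-3-enal
Conditions: Dess–Martin periodinane, pyridine, CH2Cl2, 0 °C; used at once
Reagents that add atoms: none
Why: Buffered Dess–Martin oxidation gives the β,γ-unsaturated aldehyde without moving the olefin into conjugation.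

Step 6
Reactants: 7 (4R,5Z)-6-iodo-1-methoxyhept-5-en-2-yn-4-ol; 13 (3E)-6-[(tert-butyldimethylsilyl)oxy]-4-methylhex-3-enal
Product: 14 (4R,5Z,7S,9E)-12-[(tert-butyldimethylsilyl)oxy]-1-methoxy-6,10-dimethyldodeca-5,9-dien-2-yne-4,7-diol
Conditions: CrCl2 (4 equiv), NiCl2 (5 mol %), (R)-N-[2-(4-isopropyl-4,5-dihydrooxazol-2-yl)-6-methylphenyl]methanesulfonamide (4.4 equiv), Et3N (4.4 equiv), THF, rt
Reagents that add atoms: none
Why: Asymmetric Nozaki–Hiyama–Kishi coupling tolerates the free hydroxyl and the alkyne and keeps the Z olefin, and the chromium-bound chiral sulfonamide selects the aldehyde face to give the 7S carbinol (C3), the minor epimer being removed by chromatography.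

Step 7
Reactants: 14 (4R,5Z,7S,9E)-12-[(tert-butyldimethylsilyl)oxy]-1-methoxy-6,10-dimethyldodeca-5,9-dien-2-yne-4,7-diol
Product: 16 (2Z,4R,5Z,7S,9E)-12-[(tert-butyldimethylsilyl)oxy]-2-iodo-1-methoxy-6,10-dimethyldodeca-2,5,9-triene-4,7-diol, via cyclic alkenylaluminate 15 (not isolated)
Conditions: NaAlH2(OCH2CH2OMe)2, THF, −20 → 0 °C; then I2, −78 °C
Reagents that add atoms: iodine, II
Why: The propargylic C4 hydroxyl directs trans-hydroalumination so that aluminium (then iodine) sits on C2 cis to the carbinol, and holding the mixture at or below 0 °C keeps the β-methoxy alkenylalanate from eliminating to an allene.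

Step 8
Reactants: 16 (2Z,4R,5Z,7S,9E)-12-[(tert-butyldimethylsilyl)oxy]-2-iodo-1-methoxy-6,10-dimethyldodeca-2,5,9-triene-4,7-diol
Product: 17 (5R)-5-[(1Z,3S,5E)-8-[(tert-butyldimethylsilyl)oxy]-3-hydroxy-2,6-dimethylocta-1,5-dien-1-yl]-3-(methoxymethyl)furan-2(5H)-one
Conditions: PdCl2(PPh3)2 (5 mol %), CO (1 atm), K2CO3, THF, rt
Reagents that add atoms: carbon monoxide, [C-]#[O+]
Why: Palladium-catalysed carbonylative lactonisation, in which zerovalent palladium inserts into the carbon–iodine bond, CO insertion follows and the cis hydroxyl captures the acylpalladium to close the butenolide (C12 introduced) without touching the carbinol centre.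

Step 9
Reactants: 17 (5R)-5-[(1Z,3S,5E)-8-[(tert-butyldimethylsilyl)oxy]-3-hydroxy-2,6-dimethylocta-1,5-dien-1-yl]-3-(methoxymethyl)furan-2(5H)-one; 18 (2R)-2-methylbutanoic acid
Product: 19 (1Z,3S,5E)-8-[(tert-butyldimethylsilyl)oxy]-1-[(2R)-4-(methoxymethyl)-5-oxo-2,5-dihydrofuran-2-yl]-2,6-dimethylocta-1,5-dien-3-yl (2R)-2-methylbutanoate
Conditions: N,N'-diisopropylcarbodiimide, DMAP (10 mol %), CH2Cl2, 0 °C
Reagents that add atoms: none
Why: Steglich esterification of the only free hydroxyl (C3) proceeds with retention at both stereocentres under conditions mild enough for the base-sensitive γ-alkenyl butenolide.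

Step 10
Reactants: 19 (1Z,3S,5E)-8-[(tert-butyldimethylsilyl)oxy]-1-[(2R)-4-(methoxymethyl)-5-oxo-2,5-dihydrofuran-2-yl]-2,6-dimethylocta-1,5-dien-3-yl (2R)-2-methylbutanoate
Product: 20 (1Z,3S,5E)-8-hydroxy-1-[(2R)-4-(methoxymethyl)-5-oxo-2,5-dihydrofuran-2-yl]-2,6-dimethylocta-1,5-dien-3-yl (2R)-2-methylbutanoate
Conditions: HF·pyridine, pyridine, THF, 0 °C → rt
Reagents that add atoms: none
Why: Buffered fluoride desilylation frees the primary alcohol without the basic conditions that would deprotonate the butenolide γ-position or cleave the ester.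

Step 11
Reactants: 20 (1Z,3S,5E)-8-hydroxy-1-[(2R)-4-(methoxymethyl)-5-oxo-2,5-dihydrofuran-2-yl]-2,6-dimethylocta-1,5-dien-3-yl (2R)-2-methylbutanoate
Product: 21 (1Z,3S,5E)-1-[(2R)-4-(methoxymethyl)-5-oxo-2,5-dihydrofuran-2-yl]-2,6-dimethyl-8-oxoocta-1,5-dien-3-yl (2R)-2-methylbutanoate
Conditions: Dess–Martin periodinane, pyridine, CH2Cl2, 0 °C; used at once
Reagents that add atoms: none
Why: Buffered Dess–Martin oxidation gives the C8 aldehyde without isomerising the β,γ-olefin.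

Step 12 (key step)
Reactants: 21 (1Z,3S,5E)-1-[(2R)-4-(methoxymethyl)-5-oxo-2,5-dihydrofuran-2-yl]-2,6-dimethyl-8-oxoocta-1,5-dien-3-yl (2R)-2-methylbutanoate
Product: 22 (3aR,4R,6E,9S,10Z,11aR)-4-hydroxy-6,10-dimethyl-3-methylidene-2-oxo-2,3,3a,4,5,8,9,11a-octahydrocyclodeca[b]furan-9-yl (2R)-2-methylbutanoate
Conditions: SmI2 (2.5 equiv), degassed THF, no HMPA, no proton donor, syringe-pump addition of 21 to 1 mM, −40 → 0 °C; then sat. aq. NH4Cl at 0 °C
Reagents that add atoms: none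
Why: Proposed new method: SmI2 turns the aldehyde into a samarium ketyl radical that adds 10-exo to C7 of the tethered butenolide on the face opposite the C6–C5 bond (trans lactone, 3aR); a second SmI2 reduces the α-carbonyl radical to a trivalent samarium enolate that expels methoxide (E1cB) to give the α-methylene lactone, and samarium bridging the ketyl oxygen and the lactone carbonyl in HMPA-free THF is expected to place the C8 oxygen on the β face (4R), although this facial preference is the least certain point of the route; the closest known reaction types are SmI2 ketyl–olefin cyclisations onto unsaturated esters and butenolides and β-elimination from samarium enolates.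

Step 13
Reactants: 23 (2E)-2-methylbut-2-en-1-ol
Product: 24 [(2R,3R)-2,3-dimethyloxiran-2-yl]methanol
Conditions: Ti(OiPr)4 (10 mol %), D-(−)-diisopropyl tartrate (12 mol %), t-BuOOH, 4 Å MS, CH2Cl2, −20 °C
Reagents that add atoms: tert-butyl hydroperoxide, CC(C)(C)OO
Why: Sharpless asymmetric epoxidation of an E trisubstituted allylic alcohol, where the D-(−)-tartrate delivers oxygen to the face that gives the 2R,3R epoxy alcohol.

Step 14
Reactants: 24 [(2R,3R)-2,3-dimethyloxiran-2-yl]methanol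
Product: 25 (2S,3R)-2,3-dimethyloxirane-2-carboxylic acid
Conditions: RuCl3 (2 mol %), NaIO4, CCl4–MeCN–H2O, rt
Reagents that add atoms: sodium periodate, [Na+].[O-]I(=O)(=O)=O; water, O
Why: Catalytic RuO4 oxidation takes the primary alcohol to the acid without opening the oxirane, and only the CIP descriptor at C2 changes (R to S), not the geometry.

Step 15
Reactants: 22 (3aR,4R,6E,9S,10Z,11aR)-4-hydroxy-6,10-dimethyl-3-methylidene-2-oxo-2,3,3a,4,5,8,9,11a-octahydrocyclodeca[b]furan-9-yl (2R)-2-methylbutanoate; 25 (2S,3R)-2,3-dimethyloxirane-2-carboxylic acid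
Product: 27 (3aR,4R,6E,9S,10Z,11aR)-6,10-dimethyl-3-methylidene-9-{[(2R)-2-methylbutanoyl]oxy}-2-oxo-2,3,3a,4,5,8,9,11a-octahydrocyclodeca[b]furan-4-yl (2S,3R)-2,3-dimethyloxirane-2-carboxylate, via mixed anhydride 26 (not isolated)
Conditions: 25, 2,4,6-trichlorobenzoyl chloride, Et3N, toluene, rt; then 22, DMAP, toluene, rt
Reagents that add atoms: none
Why: Yamaguchi esterification acylates the hindered C8 hydroxyl with retention, and the epoxy acid has no α-hydrogen and so cannot epimerise.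

Step 16
Reactants: 27 (3aR,4R,6E,9S,10Z,11aR)-6,10-dimethyl-3-methylidene-9-{[(2R)-2-methylbutanoyl]oxy}-2-oxo-2,3,3a,4,5,8,9,11a-octahydrocyclodeca[b]furan-4-yl (2S,3R)-2,3-dimethyloxirane-2-carboxylate
Product: 28 CNP0265335.4
Conditions: mCPBA (1.1 equiv), NaHCO3, CH2Cl2, 0 °C
Reagents that add atoms: 3-chloroperoxybenzoic acid, O=C(OO)c1cccc(Cl)c1
Why: Prilezhaev epoxidation is chemoselective for the only electron-rich olefin (C1=C10; C4=C5 carries two allylic acyloxy groups and the methylene lactone is electron-poor) and attacks the exposed outer face of the E olefin in the ten-membered ring, as in other germacranolides, which should give the 1R,10R (1β,10α) oxirane.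

## Compound list

1 | but-2-yn-1-ol | CC#CCO | starting material
2 | sodium 2,2-bis(2-methoxyethoxy)-3-methyl-2,5-dihydro-1,2-oxaaluminol-2-uide (cyclic alkenylaluminate) | CC1=CCO[Al-]1(OCCOC)OCCOC.[Na+] | intermediate
3 | (Z)-3-iodobut-2-en-1-ol | C/C(I)=C/CO | intermediate
4 | (Z)-3-iodobut-2-enal | C/C(I)=C/C=O | intermediate
5 | 3-methoxyprop-1-yne | COCC#C | starting material
6 | methyl(3-methoxyprop-1-yn-1-yl)zinc | C[Zn]C#CCOC | intermediate
7 | (4R,5Z)-6-iodo-1-methoxyhept-5-en-2-yn-4-ol | COCC#C[C@H](O)/C=C(/C)I | intermediate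
8 | tert-butyl(but-3-yn-1-yloxy)dimethylsilane | C#CCCO[Si](C)(C)C(C)(C)C | starting material
9 | oxirane | C1CO1 | starting material
10 | [(1E)-4-[(tert-butyldimethylsilyl)oxy]-2-methylbut-1-en-1-yl]dimethylalane | C[Al](C)/C=C(\C)CCO[Si](C)(C)C(C)(C)C | intermediate
11 | lithium butyl[(1E)-4-[(tert-butyldimethylsilyl)oxy]-2-methylbut-1-en-1-yl]dimethylaluminate | [Li+].CCCC[Al-](C)(C)/C=C(\C)CCO[Si](C)(C)C(C)(C)C | intermediate
12 | (3E)-6-[(tert-butyldimethylsilyl)oxy]-4-methylhex-3-en-1-ol | OCC/C=C(\C)CCO[Si](C)(C)C(C)(C)C | intermediate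
13 | (3E)-6-[(tert-butyldimethylsilyl)oxy]-4-methylhex-3-enal | O=CC/C=C(\C)CCO[Si](C)(C)C(C)(C)C | intermediate
14 | (4R,5Z,7S,9E)-12-[(tert-butyldimethylsilyl)oxy]-1-methoxy-6,10-dimethyldodeca-5,9-dien-2-yne-4,7-diol | COCC#C[C@H](O)/C=C(/C)[C@@H](O)C/C=C(\C)CCO[Si](C)(C)C(C)(C)C | intermediate
15 | cyclic alkenylaluminate of 14 (Al bound to C2 and O4, O7 as sodium alkoxide) | COCC1=C[C@@H](/C=C(/C)[C@@H]([O-])C/C=C(\C)CCO[Si](C)(C)C(C)(C)C)O[Al-]1(OCCOC)OCCOC.[Na+].[Na+] | intermediate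
16 | (2Z,4R,5Z,7S,9E)-12-[(tert-butyldimethylsilyl)oxy]-2-iodo-1-methoxy-6,10-dimethyldodeca-2,5,9-triene-4,7-diol | COC/C(I)=C/[C@H](O)/C=C(/C)[C@@H](O)C/C=C(\C)CCO[Si](C)(C)C(C)(C)C | intermediate
17 | (5R)-5-[(1Z,3S,5E)-8-[(tert-butyldimethylsilyl)oxy]-3-hydroxy-2,6-dimethylocta-1,5-dien-1-yl]-3-(methoxymethyl)furan-2(5H)-one | COCC1=C[C@@H](/C=C(/C)[C@@H](O)C/C=C(\C)CCO[Si](C)(C)C(C)(C)C)OC1=O | intermediate
18 | (2R)-2-methylbutanoic acid | CC[C@@H](C)C(=O)O | starting material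
19 | (1Z,3S,5E)-8-[(tert-butyldimethylsilyl)oxy]-1-[(2R)-4-(methoxymethyl)-5-oxo-2,5-dihydrofuran-2-yl]-2,6-dimethylocta-1,5-dien-3-yl (2R)-2-methylbutanoate | COCC1=C[C@@H](/C=C(/C)[C@@H](OC(=O)[C@H](C)CC)C/C=C(\C)CCO[Si](C)(C)C(C)(C)C)OC1=O | intermediate
20 | (1Z,3S,5E)-8-hydroxy-1-[(2R)-4-(methoxymethyl)-5-oxo-2,5-dihydrofuran-2-yl]-2,6-dimethylocta-1,5-dien-3-yl (2R)-2-methylbutanoate | COCC1=C[C@@H](/C=C(/C)[C@@H](OC(=O)[C@H](C)CC)C/C=C(\C)CCO)OC1=O | intermediate
21 | (1Z,3S,5E)-1-[(2R)-4-(methoxymethyl)-5-oxo-2,5-dihydrofuran-2-yl]-2,6-dimethyl-8-oxoocta-1,5-dien-3-yl (2R)-2-methylbutanoate | COCC1=C[C@@H](/C=C(/C)[C@@H](OC(=O)[C@H](C)CC)C/C=C(\C)CC=O)OC1=O | intermediate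
22 | (3aR,4R,6E,9S,10Z,11aR)-4-hydroxy-6,10-dimethyl-3-methylidene-2-oxo-2,3,3a,4,5,8,9,11a-octahydrocyclodeca[b]furan-9-yl (2R)-2-methylbutanoate (8β-hydroxy-3β-acyloxy heliangolide; 3S,6R,7R,8R) | C=C1C(=O)O[C@@H]2/C=C(/C)[C@@H](OC(=O)[C@H](C)CC)C/C=C(\C)C[C@@H](O)[C@@H]12 | intermediate
23 | (2E)-2-methylbut-2-en-1-ol | C/C=C(\C)CO | starting material
24 | [(2R,3R)-2,3-dimethyloxiran-2-yl]methanol | OC[C@@]1(C)O[C@@H]1C | intermediate
25 | (2S,3R)-2,3-dimethyloxirane-2-carboxylic acid | OC(=O)[C@@]1(C)O[C@@H]1C | intermediate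
26 | (2S,3R)-2,3-dimethyloxirane-2-carboxylic 2,4,6-trichlorobenzoic anhydride | O=C(OC(=O)[C@@]1(C)O[C@@H]1C)c1c(Cl)cc(Cl)cc1Cl | intermediate
27 | (3aR,4R,6E,9S,10Z,11aR)-6,10-dimethyl-3-methylidene-9-{[(2R)-2-methylbutanoyl]oxy}-2-oxo-2,3,3a,4,5,8,9,11a-octahydrocyclodeca[b]furan-4-yl (2S,3R)-2,3-dimethyloxirane-2-carboxylate | C=C1C(=O)O[C@@H]2/C=C(/C)[C@@H](OC(=O)[C@H](C)CC)C/C=C(\C)C[C@@H](OC(=O)[C@@]3(C)O[C@@H]3C)[C@@H]12 | intermediate
28 | CNP0265335.4, (1R,3S,4Z,6R,7R,8R,10R)-1,10-epoxy-8-{[(2S,3R)-2,3-dimethyloxirane-2-carbonyl]oxy}-3-{[(2R)-2-methylbutanoyl]oxy}germacra-4,11(13)-dien-12,6-olide | C=C1C(=O)O[C@@H]2/C=C(/C)[C@@H](OC(=O)[C@H](C)CC)C[C@H]3O[C@]3(C)C[C@@H](OC(=O)[C@@]3(C)O[C@@H]3C)[C@@H]12 | target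

## Step count and risk

Total steps: 16. Longest linear sequence: 12 (steps 1, 2, 3, 6, 7, 8, 9, 10, 11, 12, 15, 16).

Three steps most likely to fail:

**Step 12 (SmI2 macrocyclisation).** The ten-membered closure is unprecedented and may stall; if it does close, the face of the ketyl is the least predictable element, and a non-chelated transition state would give the C8 epimer. The fallback covers the epimer case and sets out from 21. The cyclisation is accepted as giving the 8-epimer, (3aR,4S,6E,9S,10Z,11aR)-4-hydroxy-6,10-dimethyl-3-methylidene-2-oxo-2,3,3a,4,5,8,9,11a-octahydrocyclodeca[b]furan-9-yl (2R)-2-methylbutanoate F1. F1 is then esterified with acid 25 under Mitsunobu conditions (PPh3, diisopropyl azodicarboxylate, toluene, 0 °C → rt) instead of the Yamaguchi acylation. This installs the ester with inversion at C8 and comes back to the route at 27 with no extra step.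

**Step 6 (ligand-controlled Nozaki–Hiyama–Kishi union).** The free hydroxyl of 7 and the unbranched aldehyde may erode the selectivity at C3. The fallback sets out from 7 and moves the stereocontrol from C–C bond formation to a ketone reduction. 7 is silylated (Et3SiCl, imidazole, CH2Cl2) to triethyl{[(4R,5Z)-6-iodo-1-methoxyhept-5-en-2-yn-4-yl]oxy}silane F2. F2 is coupled with 13 without ligand (CrCl2, cat. NiCl2, DMSO) to give (4R,5Z,9E)-12-[(tert-butyldimethylsilyl)oxy]-1-methoxy-6,10-dimethyl-4-[(triethylsilyl)oxy]dodeca-5,9-dien-2-yn-7-ol F3 as a mixture of C7 epimers. Dess–Martin oxidation gives the Z-enone (4R,5Z,9E)-12-[(tert-butyldimethylsilyl)oxy]-1-methoxy-6,10-dimethyl-4-[(triethylsilyl)oxy]dodeca-5,9-dien-2-yn-7-one F4. Corey–Bakshi–Shibata reduction with the (R)-2-methyl-oxazaborolidine and catecholborane (toluene, −78 °C; alkenyl as the large group) gives (4R,5Z,7S,9E)-12-[(tert-butyldimethylsilyl)oxy]-1-methoxy-6,10-dimethyl-4-[(triethylsilyl)oxy]dodeca-5,9-dien-2-yn-7-ol F5. Selective removal of the triethylsilyl group (pyridinium p-toluenesulfonate, MeOH, 0 °C) comes back to the route at 14.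

**Step 16 (substrate-controlled epoxidation).** If the peracid attacks the wrong face of the macrocyclic olefin, no reagent can correct it on the ring, so the fallback installs the oxirane under reagent control before ring closure. It sets out from 20. Shi epoxidation (D-fructose-derived ketone, KHSO5, K2CO3, MeCN–dimethoxymethane–H2O, 0 °C; R,R epoxides from E trisubstituted olefins) gives (1Z,3S)-4-[(2R,3R)-3-(2-hydroxyethyl)-3-methyloxiran-2-yl]-1-[(2R)-4-(methoxymethyl)-5-oxo-2,5-dihydrofuran-2-yl]-2-methylbut-1-en-3-yl (2R)-2-methylbutanoate F6. Dess–Martin oxidation gives the aldehyde (1Z,3S)-1-[(2R)-4-(methoxymethyl)-5-oxo-2,5-dihydrofuran-2-yl]-2-methyl-4-[(2R,3R)-3-methyl-3-(2-oxoethyl)oxiran-2-yl]but-1-en-3-yl (2R)-2-methylbutanoate F7. SmI2 cyclisation as in step 12 gives (1R,3S,4Z,6R,7R,8R,10R)-1,10-epoxy-8-hydroxy-3-{[(2R)-2-methylbutanoyl]oxy}germacra-4,11(13)-dien-12,6-olide F8. Yamaguchi esterification of F8 with 25 as in step 15 comes back to the route at 28.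

## Further compounds

F1 | step 12 | (3aR,4S,6E,9S,10Z,11aR)-4-hydroxy-6,10-dimethyl-3-methylidene-2-oxo-2,3,3a,4,5,8,9,11a-octahydrocyclodeca[b]furan-9-yl (2R)-2-methylbutanoate | C=C1C(=O)O[C@@H]2/C=C(/C)[C@@H](OC(=O)[C@H](C)CC)C/C=C(\C)C[C@H](O)[C@@H]12
F2 | step 6 | triethyl{[(4R,5Z)-6-iodo-1-methoxyhept-5-en-2-yn-4-yl]oxy}silane | COCC#C[C@H](O[Si](CC)(CC)CC)/C=C(/C)I
F3 | step 6 | (4R,5Z,9E)-12-[(tert-butyldimethylsilyl)oxy]-1-methoxy-6,10-dimethyl-4-[(triethylsilyl)oxy]dodeca-5,9-dien-2-yn-7-ol (C7 epimer mixture) | COCC#C[C@H](O[Si](CC)(CC)CC)/C=C(/C)C(O)C/C=C(\C)CCO[Si](C)(C)C(C)(C)C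
F4 | step 6 | (4R,5Z,9E)-12-[(tert-butyldimethylsilyl)oxy]-1-methoxy-6,10-dimethyl-4-[(triethylsilyl)oxy]dodeca-5,9-dien-2-yn-7-one | COCC#C[C@H](O[Si](CC)(CC)CC)/C=C(/C)C(=O)C/C=C(\C)CCO[Si](C)(C)C(C)(C)C
F5 | step 6 | (4R,5Z,7S,9E)-12-[(tert-butyldimethylsilyl)oxy]-1-methoxy-6,10-dimethyl-4-[(triethylsilyl)oxy]dodeca-5,9-dien-2-yn-7-ol | COCC#C[C@H](O[Si](CC)(CC)CC)/C=C(/C)[C@@H](O)C/C=C(\C)CCO[Si](C)(C)C(C)(C)C
F6 | step 16 | (1Z,3S)-4-[(2R,3R)-3-(2-hydroxyethyl)-3-methyloxiran-2-yl]-1-[(2R)-4-(methoxymethyl)-5-oxo-2,5-dihydrofuran-2-yl]-2-methylbut-1-en-3-yl (2R)-2-methylbutanoate | COCC1=C[C@@H](/C=C(/C)[C@@H](OC(=O)[C@H](C)CC)C[C@H]2O[C@]2(C)CCO)OC1=O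
F7 | step 16 | (1Z,3S)-1-[(2R)-4-(methoxymethyl)-5-oxo-2,5-dihydrofuran-2-yl]-2-methyl-4-[(2R,3R)-3-methyl-3-(2-oxoethyl)oxiran-2-yl]but-1-en-3-yl (2R)-2-methylbutanoate | COCC1=C[C@@H](/C=C(/C)[C@@H](OC(=O)[C@H](C)CC)C[C@H]2O[C@]2(C)CC=O)OC1=O
F8 | step 16 | (1R,3S,4Z,6R,7R,8R,10R)-1,10-epoxy-8-hydroxy-3-{[(2R)-2-methylbutanoyl]oxy}germacra-4,11(13)-dien-12,6-olide | C=C1C(=O)O[C@@H]2/C=C(/C)[C@@H](OC(=O)[C@H](C)CC)C[C@H]3O[C@]3(C)C[C@@H](O)[C@@H]12
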